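**Retrosynthetic overview**
1. The axial C7 isopropenyl and the C8 hydroxyl are installed last, by trans-diaxial opening of a 7α,8α-epoxide with an isopropenyl cuprate; the C9 ester comes from Mitsunobu inversion of a 9β-allylic alcohol.
2. That alcohol traces back (enone reduction, Saegusa oxidation, silylation) to a trans-fused 2-hydroxy-9-decalone.
3. Ring A is closed onto ring B by a type-two carbonyl-ene reaction of a 1,4-keto aldehyde, followed by hydroxyl-directed hydrogenation (sets C2 and C4).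
4. Key disconnection: the C1–C10 bond of the 1,4-dicarbonyl, made by coupling two enol silanes through an enolonium (reversed-polarity enolate) of the ring-B ketone.
5. Ring B is bought as 3-methylcyclohexenone and C5 is set by catalytic asymmetric conjugate addition; ring order is B, then A.

Notation: eremophilane-type locants are used in the comments (ring A = C1–C5 and C10; ring B = C5–C10; C9 carries the ester, C8 and C2 the hydroxyls, C7 the isopropenyl group, C4 and C5 the methyls); β is the face of the C5 methyl.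
Assumption: the sense of induction of the chiral ligand in step 1 is not predicted here; the ligand enantiomer that gives the 3S product is used.

**Step 1**
Reactants: 1 3-methylcyclohex-2-en-1-one; 2 isopropenylmagnesium bromide
Product: 4 trimethyl{[(3S)-3-methyl-3-(prop-1-en-2-yl)cyclohex-1-en-1-yl]oxy}silane, via bromomagnesium enolate 3 (not isolated)
Conditions: 2 (1.3 equiv), Cu(OTf)2 (3 mol%), chiral imidazolinium NHC precursor (4 mol%), Et2O, −30 °C; then TMSCl, Et3N, −30 °C → rt
Reagents that add atoms: chlorotrimethylsilane, C[Si](C)(C)Cl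
Why: Copper-catalysed asymmetric conjugate addition of a Grignard reagent to a β-substituted cyclohexenone builds the quaternary C5 centre under catalyst control, and O-silylation of the magnesium enolate fixes the C9–C10 enol regiochemistry.

**Step 2**
Reactants: 4 trimethyl{[(3S)-3-methyl-3-(prop-1-en-2-yl)cyclohex-1-en-1-yl]oxy}silane; 5 trimethyl(vinyloxy)silane
Product: 7 2-[(1R,2S)-2-methyl-6-oxo-2-(prop-1-en-2-yl)cyclohexyl]acetaldehyde, via iodine-bound enolonium 6 (not isolated)
Conditions: PhI(OAc)2 (1.3 equiv), BF3·OEt2 (1.5 equiv), CH2Cl2, −78 °C, 10 min; then 5 (3 equiv), −78 → −40 °C; cold aq. NaHCO3 quench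
Reagents that add atoms: none
Why: Proposed new method: PhI(OAc)2/BF3 turns enol silane 4 into an oxygen-bound trivalent-iodine enolate whose α-carbon (C10) is electrophilic, and the second enol silane attacks it with loss of iodobenzene, so two carbons that are both normally enolate donors are joined to give the 1,4-keto aldehyde; attack anti to the pseudoaxial isopropenyl group on the neighbouring quaternary carbon should place CH2CHO trans to it (modest dr expected, minor C10 epimer removed after step 3); the closest known reaction type is the oxidative cross-coupling of two ketone enol silanes through a preformed enolonium species, extended here to an aldehyde enol silane as nucleophile.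

**Step 3**
Reactants: 7 2-[(1R,2S)-2-methyl-6-oxo-2-(prop-1-en-2-yl)cyclohexyl]acetaldehyde
Product: 8 (4aS,7R,8aR)-7-hydroxy-4a-methyl-5-methylideneoctahydronaphthalen-1(2H)-one
Conditions: Me2AlCl (1.5 equiv), CH2Cl2, −78 → −20 °C
Reagents that add atoms: none
Why: A Lewis-acid-promoted type-two intramolecular carbonyl-ene reaction closes ring A from the two equatorial trans arms to give the trans-decalin, and because the aldehyde oxygen must sit over the alkene to take a hydrogen from the allylic methyl, the new C2 hydroxyl is expected axial (2α) with an exocyclic methylene left at C4.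

**Step 4**
Reactants: 8 (4aS,7R,8aR)-7-hydroxy-4a-methyl-5-methylideneoctahydronaphthalen-1(2H)-one
Product: 9 (4aR,5S,7S,8aR)-7-hydroxy-4a,5-dimethyloctahydronaphthalen-1(2H)-one
Conditions: H2 (1 atm), [Ir(cod)(PCy3)(py)]PF6 (3 mol%), CH2Cl2, rt
Reagents that add atoms: none
Why: Hydroxyl-directed homogeneous hydrogenation delivers hydrogen to the exocyclic alkene from the α face (the face of the axial C2 hydroxyl and opposite the axial angular methyl), so the C4 methyl ends equatorial and cis to the C5 methyl.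

**Step 5**
Reactants: 9 (4aR,5S,7S,8aR)-7-hydroxy-4a,5-dimethyloctahydronaphthalen-1(2H)-one
Product: 10 (4aR,5S,7S,8aR)-7-[(tert-butyldimethylsilyl)oxy]-4a,5-dimethyloctahydronaphthalen-1(2H)-one
Conditions: TBSCl, imidazole, DMF, 35 °C
Reagents that add atoms: tert-butyl(chloro)dimethylsilane, CC(C)(C)[Si](C)(C)Cl
Why: Silyl ether formation protects the C2 alcohol for the Mitsunobu and cuprate steps, and in the silyl ether the trans ring fusion is the thermodynamically preferred one (a cis-fused chair would put OTBS and C9 1,3-diaxial or make the C4 methyl axial), so C10 should not erode next to the ketone.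

**Step 6**
Reactants: 10 (4aR,5S,7S,8aR)-7-[(tert-butyldimethylsilyl)oxy]-4a,5-dimethyloctahydronaphthalen-1(2H)-one
Product: 13 (4aR,5S,7S,8aR)-7-[(tert-butyldimethylsilyl)oxy]-4a,5-dimethyl-4a,5,6,7,8,8a-hexahydronaphthalen-1(4H)-one, via lithium enolate 11 (not isolated), via silyl enol ether 12 (not isolated)
Conditions: LiN(i-Pr)2, THF, −78 °C; TMSCl; then Pd(OAc)2 (1.1 equiv), MeCN, rt
Reagents that add atoms: none
Why: Saegusa–Ito oxidation, in which kinetic deprotonation at the C8 methylene (not the ring-fusion C10–H), silylation and palladium-mediated dehydrosilylation give the Δ7 enone without touching existing stereocentres.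

**Step 7**
Reactants: 13 (4aR,5S,7S,8aR)-7-[(tert-butyldimethylsilyl)oxy]-4a,5-dimethyl-4a,5,6,7,8,8a-hexahydronaphthalen-1(4H)-one
Product: 14 (1S,4aR,5S,7S,8aR)-7-[(tert-butyldimethylsilyl)oxy]-4a,5-dimethyl-1,4,4a,5,6,7,8,8a-octahydronaphthalen-1-ol
Conditions: i-Bu2AlH (1.2 equiv), CH2Cl2, −78 °C; Rochelle salt work-up
Reagents that add atoms: none
Why: 1,2-Reduction of the enone by a bulky aluminium hydride, with hydride entering from the α face because the β face of C9 is screened by the 1,3-related axial angular methyl, gives the pseudoaxial 9β-alcohol.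

**Step 8**
Reactants: 15 ethyl pent-2-ynoate
Product: 16 ethyl (2Z)-3-methylpent-2-enoate
Conditions: Me2CuLi (from MeLi and CuI, 1.2 equiv), THF, −78 °C, 1 h; MeOH then aq. NH4Cl at −78 °C
Reagents that add atoms: lithium dimethylcuprate, [Li+].C[Cu-]C
Why: syn-Carbocupration of a 2-alkynoate at low temperature followed by protonation with retention places the new methyl cis to hydrogen and therefore ethyl cis to the ester, which is the Z enoate.

**Step 9**
Reactants: 16 ethyl (2Z)-3-methylpent-2-enoate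
Product: 17 (2Z)-3-methylpent-2-enoic acid
Conditions: LiOH, THF/MeOH/H2O, rt; then 1 M HCl
Reagents that add atoms: lithium hydroxide, [Li+].[OH-]
Why: Saponification frees the acid, and the geometry of the β,β-disubstituted enoate is retained under mild hydroxide conditions.

**Step 10**
Reactants: 14 (1S,4aR,5S,7S,8aR)-7-[(tert-butyldimethylsilyl)oxy]-4a,5-dimethyl-1,4,4a,5,6,7,8,8a-octahydronaphthalen-1-ol; 17 (2Z)-3-methylpent-2-enoic acid
Product: 18 (1R,4aR,5S,7S,8aR)-7-[(tert-butyldimethylsilyl)oxy]-4a,5-dimethyl-1,4,4a,5,6,7,8,8a-octahydronaphthalen-1-yl (2Z)-3-methylpent-2-enoate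
Conditions: PPh3, DIAD, THF, 0 °C → rt
Reagents that add atoms: none
Why: Mitsunobu esterification displaces the oxyphosphonium by SN2 with inversion, turning the readily made 9β-alcohol into the equatorial 9α-ester and installing the side chain in the same step.

**Step 11**
Reactants: 18 (1R,4aR,5S,7S,8aR)-7-[(tert-butyldimethylsilyl)oxy]-4a,5-dimethyl-1,4,4a,5,6,7,8,8a-octahydronaphthalen-1-yl (2Z)-3-methylpent-2-enoate
Product: 19 (1S,2R,3R,4aR,5S,7S,8aR)-7-[(tert-butyldimethylsilyl)oxy]-2,3-epoxy-4a,5-dimethyldecahydronaphthalen-1-yl (2Z)-3-methylpent-2-enoate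
Conditions: mCPBA, NaHCO3, CH2Cl2, 0 °C
Reagents that add atoms: 3-chloroperbenzoic acid, OOC(=O)c1cccc(Cl)c1
Why: Peracid (Prilezhaev) epoxidation leaves the electron-poor enoate alkene alone and attacks the ring alkene from the α face, opposite the axial angular methyl (as with steroid Δ2 olefins), giving the 7α,8α-epoxide.

**Step 12**
Reactants: 19 (1S,2R,3R,4aR,5S,7S,8aR)-7-[(tert-butyldimethylsilyl)oxy]-2,3-epoxy-4a,5-dimethyldecahydronaphthalen-1-yl (2Z)-3-methylpent-2-enoate; 2 isopropenylmagnesium bromide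
Product: 20 (1S,2R,3R,4aR,5S,7S,8aR)-7-[(tert-butyldimethylsilyl)oxy]-2-hydroxy-4a,5-dimethyl-3-(prop-1-en-2-yl)decahydronaphthalen-1-yl (2Z)-3-methylpent-2-enoate
Conditions: 2 (4 equiv), CuI (2 equiv), THF/Me2S, −40 → −10 °C; aq. NH4Cl
Reagents that add atoms: none
Why: Fürst–Plattner (trans-diaxial) epoxide opening by a magnesium cuprate at C7 from the β face gives axial 7β-isopropenyl and axial 8α-OH, the same regiochemistry as opening of steroidal 2α,3α-epoxides at C2, while attack at C8 would need a twist-boat and lies next to the acyloxy carbon; the β,β-disubstituted enoate is a poor cuprate acceptor and an acyl shift to the axial C8 oxygen is uphill.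

**Step 13**
Reactants: 20 (1S,2R,3R,4aR,5S,7S,8aR)-7-[(tert-butyldimethylsilyl)oxy]-2-hydroxy-4a,5-dimethyl-3-(prop-1-en-2-yl)decahydronaphthalen-1-yl (2Z)-3-methylpent-2-enoate
Product: 21 (1S,2R,3R,4aR,5S,7S,8aR)-2,7-dihydroxy-4a,5-dimethyl-3-(prop-1-en-2-yl)decahydronaphthalen-1-yl (2Z)-3-methylpent-2-enoate
Conditions: HF·pyridine, THF, 0 °C → rt
Reagents that add atoms: none
Why: Fluoride-mediated desilylation under mildly acidic conditions frees the C2 alcohol without acyl migration or E/Z isomerisation.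

**Compound list**
1 | 3-methylcyclohex-2-en-1-one | CC1=CC(=O)CCC1 | starting material
2 | isopropenylmagnesium bromide | C=C(C)[Mg]Br | starting material
3 | bromo{[(3S)-3-methyl-3-(prop-1-en-2-yl)cyclohex-1-en-1-yl]oxy}magnesium | C1CCC(O[Mg]Br)=C[C@@]1(C)C(C)=C | intermediate
4 | trimethyl{[(3S)-3-methyl-3-(prop-1-en-2-yl)cyclohex-1-en-1-yl]oxy}silane | C1CCC(O[Si](C)(C)C)=C[C@@]1(C)C(C)=C | intermediate
5 | trimethyl(vinyloxy)silane | C=CO[Si](C)(C)C | starting material
6 | acetoxy{[(3S)-3-methyl-3-(prop-1-en-2-yl)cyclohex-1-en-1-yl]oxy}(phenyl)-λ3-iodane (enolonium species, drawn oxygen-bound) | C1CCC(O[I](OC(C)=O)c2ccccc2)=C[C@@]1(C)C(C)=C | intermediate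
7 | 2-[(1R,2S)-2-methyl-6-oxo-2-(prop-1-en-2-yl)cyclohexyl]acetaldehyde | O=CC[C@H]1C(=O)CCC[C@]1(C)C(C)=C | intermediate
8 | (4aS,7R,8aR)-7-hydroxy-4a-methyl-5-methylideneoctahydronaphthalen-1(2H)-one | C1C[C@]2(C)C(=C)C[C@H](O)C[C@H]2C(=O)C1 | intermediate
9 | (4aR,5S,7S,8aR)-7-hydroxy-4a,5-dimethyloctahydronaphthalen-1(2H)-one | C1C[C@]2(C)[C@@H](C)C[C@H](O)C[C@H]2C(=O)C1 | intermediate
10 | (4aR,5S,7S,8aR)-7-[(tert-butyldimethylsilyl)oxy]-4a,5-dimethyloctahydronaphthalen-1(2H)-one | C1C[C@]2(C)[C@@H](C)C[C@H](O[Si](C)(C)C(C)(C)C)C[C@H]2C(=O)C1 | intermediate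
11 | lithium (4aR,5S,7S,8aR)-7-[(tert-butyldimethylsilyl)oxy]-4a,5-dimethyl-3,4,4a,5,6,7,8,8a-octahydronaphthalen-1-olate | C1C[C@]2(C)[C@@H](C)C[C@H](O[Si](C)(C)C(C)(C)C)C[C@H]2C(O[Li])=C1 | intermediate
12 | (4aR,5S,7S,8aR)-7-[(tert-butyldimethylsilyl)oxy]-4a,5-dimethyl-1-[(trimethylsilyl)oxy]-3,4,4a,5,6,7,8,8a-octahydronaphthalene | C1C[C@]2(C)[C@@H](C)C[C@H](O[Si](C)(C)C(C)(C)C)C[C@H]2C(O[Si](C)(C)C)=C1 | intermediate
13 | (4aR,5S,7S,8aR)-7-[(tert-butyldimethylsilyl)oxy]-4a,5-dimethyl-4a,5,6,7,8,8a-hexahydronaphthalen-1(4H)-one | C1C[C@]2(C)[C@@H](C)C[C@H](O[Si](C)(C)C(C)(C)C)C[C@H]2C(=O)C=1 | intermediate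
14 | (1S,4aR,5S,7S,8aR)-7-[(tert-butyldimethylsilyl)oxy]-4a,5-dimethyl-1,4,4a,5,6,7,8,8a-octahydronaphthalen-1-ol | C1C[C@]2(C)[C@@H](C)C[C@H](O[Si](C)(C)C(C)(C)C)C[C@H]2[C@@H](O)C=1 | intermediate
15 | ethyl pent-2-ynoate | CCC#CC(=O)OCC | starting material
16 | ethyl (2Z)-3-methylpent-2-enoate | CCOC(=O)/C=C(/C)CC | intermediate
17 | (2Z)-3-methylpent-2-enoic acid | OC(=O)/C=C(/C)CC | intermediate
18 | (1R,4aR,5S,7S,8aR)-7-[(tert-butyldimethylsilyl)oxy]-4a,5-dimethyl-1,4,4a,5,6,7,8,8a-octahydronaphthalen-1-yl (2Z)-3-methylpent-2-enoate | C1C[C@]2(C)[C@@H](C)C[C@H](O[Si](C)(C)C(C)(C)C)C[C@H]2[C@H](OC(=O)/C=C(/C)CC)C=1 | intermediate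
19 | (1S,2R,3R,4aR,5S,7S,8aR)-7-[(tert-butyldimethylsilyl)oxy]-2,3-epoxy-4a,5-dimethyldecahydronaphthalen-1-yl (2Z)-3-methylpent-2-enoate | O1[C@@H]2C[C@]3(C)[C@@H](C)C[C@H](O[Si](C)(C)C(C)(C)C)C[C@H]3[C@H](OC(=O)/C=C(/C)CC)[C@H]12 | intermediate
20 | (1S,2R,3R,4aR,5S,7S,8aR)-7-[(tert-butyldimethylsilyl)oxy]-2-hydroxy-4a,5-dimethyl-3-(prop-1-en-2-yl)decahydronaphthalen-1-yl (2Z)-3-methylpent-2-enoate | C=C(C)[C@H]1C[C@]2(C)[C@@H](C)C[C@H](O[Si](C)(C)C(C)(C)C)C[C@H]2[C@H](OC(=O)/C=C(/C)CC)[C@@H]1O | intermediate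
21 | (1S,2R,3R,4aR,5S,7S,8aR)-2,7-dihydroxy-4a,5-dimethyl-3-(prop-1-en-2-yl)decahydronaphthalen-1-yl (2Z)-3-methylpent-2-enoate | C=C(C)[C@H]1C[C@]2(C)[C@@H](C)C[C@H](O)C[C@H]2[C@H](OC(=O)/C=C(/C)CC)[C@@H]1O | target

**Totals and risks**
Total step count: 13. Longest linear sequence: 11 (steps 1–7 and 10–13; steps 8–9 make the acid).

The three steps most likely to fail:

Step 2 (enolonium cross-coupling). The aldehyde enol silane is an untested nucleophile, the electrophilic carbon sits next to a quaternary centre, and BF3 could trigger premature cyclisation of the product. The fallback sets out from 4 and comes back at 7. MeLi (THF, 0 °C) cleaves the silyl enol ether to the lithium enolate, which is added to nitroethylene at −78 °C to give (2R,3S)-3-methyl-2-(2-nitroethyl)-3-(prop-1-en-2-yl)cyclohexan-1-one F1. A Nef reaction (NaOMe, MeOH; then buffered aqueous TiCl3) converts the nitro group into the aldehyde of 7. The nitroalkene serves as the same α-carbonyl cation equivalent, but by conjugate addition instead of oxidative coupling.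

Step 10 (Mitsunobu at a hindered allylic carbinol). SN2′ attack at C7 and elimination to the diene can compete with direct inversion. The fallback sets out from 13 and comes back at 19. The enone is epoxidised first (H2O2, NaOH, MeOH, 0 °C; peroxide adds from the α face) to (2R,3R,4aR,5S,7S,8aR)-7-[(tert-butyldimethylsilyl)oxy]-2,3-epoxy-4a,5-dimethyloctahydronaphthalen-1(2H)-one F2. Reduction (i-Bu2AlH, CH2Cl2, −78 °C) gives (1R,2S,3R,4aR,5S,7S,8aR)-7-[(tert-butyldimethylsilyl)oxy]-2,3-epoxy-4a,5-dimethyldecahydronaphthalen-1-ol F3. The Mitsunobu esterification with 17 is then run on this saturated carbinol, where no SN2′ path exists, and gives 19.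

Step 12 (cuprate opening of the epoxide). Attack at C7 is syn-axial to the angular methyl, the nucleophile is branched, and an ester sits on the neighbouring carbon. The fallback sets out from 19 and comes back at 20. The epoxide is opened with the slim alkynylalane Et2AlC≡CH (toluene, 0 °C; alkynylalanes open epoxides trans-diaxially and tolerate esters) to (1S,2R,3R,4aR,5S,7S,8aR)-7-[(tert-butyldimethylsilyl)oxy]-3-ethynyl-2-hydroxy-4a,5-dimethyldecahydronaphthalen-1-yl (2Z)-3-methylpent-2-enoate F4. Zirconium-catalysed methylalumination of the terminal alkyne (Me3Al, Cp2ZrCl2, CH2Cl2, rt; then H2O) puts methyl on the internal carbon and, after protonolysis, gives the isopropenyl group of 20.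

**Further compounds**
F1 | step 2 | (2R,3S)-3-methyl-2-(2-nitroethyl)-3-(prop-1-en-2-yl)cyclohexan-1-one | [O-][N+](=O)CC[C@H]1C(=O)CCC[C@]1(C)C(C)=C
F2 | step 10 | (2R,3R,4aR,5S,7S,8aR)-7-[(tert-butyldimethylsilyl)oxy]-2,3-epoxy-4a,5-dimethyloctahydronaphthalen-1(2H)-one | O1[C@@H]2C[C@]3(C)[C@@H](C)C[C@H](O[Si](C)(C)C(C)(C)C)C[C@H]3C(=O)[C@H]12
F3 | step 10 | (1R,2S,3R,4aR,5S,7S,8aR)-7-[(tert-butyldimethylsilyl)oxy]-2,3-epoxy-4a,5-dimethyldecahydronaphthalen-1-ol | O1[C@@H]2C[C@]3(C)[C@@H](C)C[C@H](O[Si](C)(C)C(C)(C)C)C[C@H]3[C@@H](O)[C@H]12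
F4 | step 12 | (1S,2R,3R,4aR,5S,7S,8aR)-7-[(tert-butyldimethylsilyl)oxy]-3-ethynyl-2-hydroxy-4a,5-dimethyldecahydronaphthalen-1-yl (2Z)-3-methylpent-2-enoate | C#C[C@H]1C[C@]2(C)[C@@H](C)C[C@H](O[Si](C)(C)C(C)(C)C)C[C@H]2[C@H](OC(=O)/C=C(/C)CC)[C@@H]1O
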